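**Plan**

- Feature used: ring A carries at C6 a benzylic CH2 (C1″) attached to the E-trisubstituted C2″=C3″ alkene with its C3″ methyl. This is the pattern left by a terminal alkyne that has been methylmetalated syn and joined to an arylmethyl halide.
- Retrosynthetic cuts, in order: C2–C1′ (B-ring aryl removed from a chromone); then the pyranone ring (O1–C2, C3–C4 and C4–C4a, back to a para-phenol, formaldehyde and an ethynyl unit); then C1″–C2″ together with C3″–CH3.
- Forward: an (R)-silyloxy enyne and a 2,6-bis(MOM)-4-silyloxybenzyl chloride are each made in four steps and joined with AlMe3 in one pot. The para-phenol is then unmasked, ring C is grown from it (formylation, ethynylation, oxidation–cyclisation), ring B is added and all protecting groups are removed.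
- Stereochemistry: C6″ (R) comes from a CBS reduction; the 2″E alkene from syn-carboalumination and a stereoretentive coupling; C2 (S) from a Rh/chiral bisphosphine conjugate arylation.
- Regiochemistry: the benzylic carbon is the former formyl carbon and only the para oxygen is silylated, so that oxygen alone becomes O1 and the chain ends up at C6, not C8.

Key step: step 9

Remark on numbering: flavanone numbering is used for the core, and doubly primed numbers for the C10 chain (C1″ benzylic, C6″ carbinol).

Assumption: the Rh/(S)-biaryl bisphosphine catalyst is taken to attack the chromone with the same facial sense as it shows with cyclohexenone (aryl to the Re face of C2, giving 2S). A model run on 5,7-bis(methoxymethoxy)chromone would confirm the ligand hand before advanced material is committed; the (R)-ligand is used if the sense is reversed.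

**Route**

Step 1
Reactants: 1 pent-4-ynoic acid
Product: 3 N-methoxy-N-methylpent-4-ynamide, via 1-(pent-4-ynoyl)imidazole 2 (not isolated)
Conditions: CDI, CH2Cl2, rt; then MeNH(OMe)·HCl, rt
Reagents that add atoms: N,O-dimethylhydroxylamine hydrochloride, CNOC.Cl
Why: CDI activation followed by aminolysis of the acyl imidazolide is a standard amide coupling to Weinreb amides and leaves the terminal alkyne untouched.

Step 2
Reactants: 3 N-methoxy-N-methylpent-4-ynamide; 4 isopropenylmagnesium bromide (THF solution)
Product: 5 2-methylhept-1-en-6-yn-3-one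
Conditions: 4 (2.2 equiv), THF, −20 → 0 °C; inverse quench into cold 1 M HCl
Reagents that add atoms: none
Why: In this Weinreb ketone synthesis the chelated tetrahedral magnesium adduct prevents over-addition, the excess Grignard covers partial deprotonation of the alkyne, and the inverse acidic quench keeps the liberated hydroxylamine from adding to the enone.

Step 3
Reactants: 5 2-methylhept-1-en-6-yn-3-one
Product: 6 (3R)-2-methylhept-1-en-6-yn-3-ol
Conditions: (S)-Me-CBS (0.2 equiv), catecholborane, toluene, −78 °C; MeOH, then aq. NaOH wash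
Reagents that add atoms: none
Why: In this Corey–Bakshi–Shibata reduction the α-branched alkenyl group acts as the large substituent, so the (S)-oxazaborolidine should deliver hydride to the Si face of the ketone and set C3 as R, while catecholborane at −78 °C spares the alkyne and the 1,1-disubstituted alkene.

Step 4
Reactants: 6 (3R)-2-methylhept-1-en-6-yn-3-ol
Product: 7 (3R)-3-(tert-butyldimethylsilyloxy)-2-methylhept-1-en-6-yne
Conditions: TBSCl, imidazole, DMF, rt
Reagents that add atoms: tert-butyldimethylsilyl chloride, CC(C)(C)[Si](C)(C)Cl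
Why: Imidazole-mediated silylation of a secondary alcohol is routine and does not touch the stereocentre.

Step 5
Reactants: 8 2,4,6-trihydroxybenzaldehyde
Product: 9 2,6-dihydroxy-4-(triisopropylsilyloxy)benzaldehyde
Conditions: TIPSCl (1.05 equiv), imidazole, DMF, 0 °C
Reagents that add atoms: triisopropylsilyl chloride, CC(C)[Si](Cl)(C(C)C)C(C)C
Why: Regioselective phenol silylation is expected because the 4-OH is the most acidic hydroxyl and the only one neither flanking nor hydrogen-bonded to the formyl group, so one equivalent of a bulky silyl chloride should take it alone.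

Step 6
Reactants: 9 2,6-dihydroxy-4-(triisopropylsilyloxy)benzaldehyde
Product: 10 2,6-bis(methoxymethoxy)-4-(triisopropylsilyloxy)benzaldehyde
Conditions: MOMCl (3 equiv), i-Pr2NEt, CH2Cl2, 0 °C → reflux
Reagents that add atoms: chloromethyl methyl ether, COCCl
Why: O-alkylation of the two chelated ortho-phenols with MOMCl and a hindered amine base (MOM ether formation) is standard under forcing conditions, which the aryl TIPS ether tolerates.

Step 7
Reactants: 10 2,6-bis(methoxymethoxy)-4-(triisopropylsilyloxy)benzaldehyde
Product: 11 [2,6-bis(methoxymethoxy)-4-(triisopropylsilyloxy)phenyl]methanol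
Conditions: NaBH4, THF/MeOH, 0 °C
Reagents that add atoms: none
Why: Borohydride reduction of an aryl aldehyde is fast at 0 °C and leaves the acetals and the silyl ether intact.

Step 8
Reactants: 11 [2,6-bis(methoxymethoxy)-4-(triisopropylsilyloxy)phenyl]methanol
Product: 13 2,6-bis(methoxymethoxy)-4-(triisopropylsilyloxy)benzyl chloride, via benzylic mesylate 12 (not isolated)
Conditions: MsCl, Et3N, CH2Cl2, −20 → 0 °C; cold NaHCO3 wash, dried, concentrated cold and used at once
Reagents that add atoms: methanesulfonyl chloride, CS(=O)(=O)Cl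
Why: Mesylation of a strongly electron-rich benzylic alcohol is followed in situ by chloride displacement of the labile mesylate (SN1-like substitution) under non-acidic conditions that keep the MOM acetals, and immediate use limits self-alkylation of the chloride.

Step 9
Reactants: 7 (3R)-3-(tert-butyldimethylsilyloxy)-2-methylhept-1-en-6-yne; 14 trimethylaluminium; 13 2,6-bis(methoxymethoxy)-4-(triisopropylsilyloxy)benzyl chloride
Product: 16 2-[(2E,6R)-6-(tert-butyldimethylsilyloxy)-3,7-dimethylocta-2,7-dien-1-yl]-1,3-bis(methoxymethoxy)-5-(triisopropylsilyloxy)benzene, via (E)-alkenyldimethylalane 15 (not isolated)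
Conditions: 7, AlMe3 (2 equiv), Cp2ZrCl2 (0.25 equiv), ClCH2CH2Cl, 0 °C → rt; volatiles removed in vacuo, THF; then 13 (0.8 equiv), Ni(PPh3)4 (5 mol %, from NiCl2(PPh3)2/n-BuLi), THF, 0 °C → rt
Reagents that add atoms: none
Why: Negishi zirconium-catalysed carboalumination adds methyl and aluminium syn across the terminal alkyne of 7 with methyl at the internal carbon, so alane 15 should have the E geometry and already carries the C3″–CH3 bond. After volatile AlMe3 is stripped and the solvent changed to THF, Ni(0) inserts into the benzylic C–Cl bond of 13, the alkenyl group transmetalates from aluminium to nickel, and reductive elimination forms C1″–C2″ with retention of alkene geometry. The closest known reaction type is the carboalumination/Ni- or Pd-catalysed benzylic chloride coupling used for polyprenylated arenes and quinones. No ring closes and no stereocentre is created; the C6″ centre from step 3 is remote and untouched. The step needs terminal-aluminium regioselectivity and syn addition (secured by the unhindered terminal alkyne), alkyne-over-alkene chemoselectivity (1,1-disubstituted alkenes are inert to Cp2ZrCl2/AlMe3) and alkenyl-over-methyl transfer (secured by removing excess AlMe3 and by the faster sp2 transmetalation). Because the chloromethyl carbon is the former formyl carbon, the chain can only sit between the two MOM-protected oxygens.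

Step 10
Reactants: 16 2-[(2E,6R)-6-(tert-butyldimethylsilyloxy)-3,7-dimethylocta-2,7-dien-1-yl]-1,3-bis(methoxymethoxy)-5-(triisopropylsilyloxy)benzene
Product: 17 4-[(2E,6R)-6-(tert-butyldimethylsilyloxy)-3,7-dimethylocta-2,7-dien-1-yl]-3,5-bis(methoxymethoxy)phenol
Conditions: TBAF (1.1 equiv), AcOH (1.1 equiv), THF, 0 °C → rt
Reagents that add atoms: none
Why: Chemoselective fluoride desilylation is expected because aryl silyl ethers are cleaved far faster than secondary alkyl silyl ethers (phenoxide is the better leaving group), and the acetic acid buffer keeps the medium mild for the TBS ether.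

Step 11
Reactants: 17 4-[(2E,6R)-6-(tert-butyldimethylsilyloxy)-3,7-dimethylocta-2,7-dien-1-yl]-3,5-bis(methoxymethoxy)phenol
Product: 18 3-[(2E,6R)-6-(tert-butyldimethylsilyloxy)-3,7-dimethylocta-2,7-dien-1-yl]-6-hydroxy-2,4-bis(methoxymethoxy)benzaldehyde
Conditions: MgCl2, Et3N, (CH2O)n, MeCN, reflux
Reagents that add atoms: paraformaldehyde (as formaldehyde), C=O
Why: In the Casnati–Skattebøl ortho-formylation the magnesium phenoxide delivers formaldehyde to the ortho carbon through a chelate and a second formaldehyde oxidises the resulting benzylic alkoxide; the two ortho positions are equivalent by symmetry and the basic medium spares the acetals, the silyl ether and both alkenes.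

Step 12
Reactants: 18 3-[(2E,6R)-6-(tert-butyldimethylsilyloxy)-3,7-dimethylocta-2,7-dien-1-yl]-6-hydroxy-2,4-bis(methoxymethoxy)benzaldehyde; 19 ethynylmagnesium bromide (THF solution)
Product: 20 1-{3-[(2E,6R)-6-(tert-butyldimethylsilyloxy)-3,7-dimethylocta-2,7-dien-1-yl]-6-hydroxy-2,4-bis(methoxymethoxy)phenyl}prop-2-yn-1-ol (both carbinol epimers)
Conditions: 19 (3.5 equiv), THF, −20 °C → rt; sat. NH4Cl; crude material taken on directly
Reagents that add atoms: none
Why: Grignard addition of an acetylide to a salicylaldehyde proceeds after the first equivalent has deprotonated the phenol, and the new carbinol centre is of no consequence because it is oxidised in the next step.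

Step 13
Reactants: 20 1-{3-[(2E,6R)-6-(tert-butyldimethylsilyloxy)-3,7-dimethylocta-2,7-dien-1-yl]-6-hydroxy-2,4-bis(methoxymethoxy)phenyl}prop-2-yn-1-ol
Product: 22 6-[(2E,6R)-6-(tert-butyldimethylsilyloxy)-3,7-dimethylocta-2,7-dien-1-yl]-5,7-bis(methoxymethoxy)-4H-chromen-4-one, via 2-hydroxyaryl ethynyl ketone 21 (not isolated)
Conditions: activated MnO2 (excess), CH2Cl2, rt; filtered; Et3N (cat.), CH2Cl2, rt
Reagents that add atoms: none
Why: MnO2 oxidation of the benzylic–propargylic alcohol gives the ynone, whose only free phenol adds to the unsubstituted alkyne terminus in a base-catalysed 6-endo-dig oxa-Michael cyclisation, so the chromone with the chain at C6 is the single possible ring.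

Step 14
Reactants: 23 4-bromobenzene-1,2-diol
Product: 24 4-bromo-1,2-bis(methoxymethoxy)benzene
Conditions: MOMCl (2.5 equiv), i-Pr2NEt, CH2Cl2, 0 °C → rt
Reagents that add atoms: chloromethyl methyl ether, COCCl
Why: MOM ether formation on a catechol with MOMCl and a hindered amine base is routine.

Step 15
Reactants: 24 4-bromo-1,2-bis(methoxymethoxy)benzene
Product: 26 [3,4-bis(methoxymethoxy)phenyl]boronic acid, via aryllithium 25 (not isolated)
Conditions: n-BuLi, THF, −78 °C; B(Oi-Pr)3, −78 °C → rt; aq. NH4Cl
Reagents that add atoms: triisopropyl borate, CC(C)OB(OC(C)C)OC(C)C; water, O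
Why: Bromine–lithium exchange outruns MOM-directed ortho-lithiation at −78 °C, the aryllithium is trapped by the borate (lithiation–borylation), and the near-neutral hydrolysis keeps the MOM acetals.

Step 16
Reactants: 22 6-[(2E,6R)-6-(tert-butyldimethylsilyloxy)-3,7-dimethylocta-2,7-dien-1-yl]-5,7-bis(methoxymethoxy)-4H-chromen-4-one; 26 [3,4-bis(methoxymethoxy)phenyl]boronic acid
Product: 27 (2S)-2-[3,4-bis(methoxymethoxy)phenyl]-6-[(2E,6R)-6-(tert-butyldimethylsilyloxy)-3,7-dimethylocta-2,7-dien-1-yl]-5,7-bis(methoxymethoxy)-2,3-dihydro-4H-chromen-4-one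
Conditions: [Rh(OH)((S)-MeO-F12-BIPHEP)]2 (cat.), 26 (2.5 equiv), toluene/H2O, 40 °C
Reagents that add atoms: none
Why: In this Hayashi–Miyaura Rh(I)-catalysed asymmetric conjugate addition the aryl–rhodium species inserts across C2=C3 of the chromone from the Re face of C2 under control of the electron-poor chiral bisphosphine and the rhodium enolate is protonated by water, which should set C2 as S; the base-free medium disfavours retro-oxa-Michael ring opening and the isolated alkenes are not acceptors.

Step 17
Reactants: 27 (2S)-2-[3,4-bis(methoxymethoxy)phenyl]-6-[(2E,6R)-6-(tert-butyldimethylsilyloxy)-3,7-dimethylocta-2,7-dien-1-yl]-5,7-bis(methoxymethoxy)-2,3-dihydro-4H-chromen-4-one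
Product: 28 (2S)-2-(3,4-dihydroxyphenyl)-5,7-dihydroxy-6-[(2E,6R)-6-hydroxy-3,7-dimethylocta-2,7-dien-1-yl]-2,3-dihydro-4H-chromen-4-one (CNP0252544.1)
Conditions: 3 M aq. HCl/MeOH, rt → 40 °C
Reagents that add atoms: none
Why: Acid-catalysed acetal exchange converts the four aryl MOM ethers into dimethoxymethane and methanolysis removes the TBS ether (global acidic deprotection), and the low temperature is chosen so that neither C2 nor C6″ should be epimerised.

**Compound list**

1 | pent-4-ynoic acid | C#CCCC(=O)O | starting material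
2 | 1-(pent-4-ynoyl)imidazole | C#CCCC(=O)n1ccnc1 | intermediate
3 | N-methoxy-N-methylpent-4-ynamide | C#CCCC(=O)N(C)OC | intermediate
4 | isopropenylmagnesium bromide | C=C(C)[Mg]Br | starting material
5 | 2-methylhept-1-en-6-yn-3-one | C=C(C)C(=O)CCC#C | intermediate
6 | (3R)-2-methylhept-1-en-6-yn-3-ol | C=C(C)[C@H](O)CCC#C | intermediate
7 | (3R)-3-(tert-butyldimethylsilyloxy)-2-methylhept-1-en-6-yne | C=C(C)[C@H](O[Si](C)(C)C(C)(C)C)CCC#C | intermediate
8 | 2,4,6-trihydroxybenzaldehyde | O=Cc1c(O)cc(O)cc1O | starting material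
9 | 2,6-dihydroxy-4-(triisopropylsilyloxy)benzaldehyde | O=Cc1c(O)cc(O[Si](C(C)C)(C(C)C)C(C)C)cc1O | intermediate
10 | 2,6-bis(methoxymethoxy)-4-(triisopropylsilyloxy)benzaldehyde | O=Cc1c(OCOC)cc(O[Si](C(C)C)(C(C)C)C(C)C)cc1OCOC | intermediate
11 | [2,6-bis(methoxymethoxy)-4-(triisopropylsilyloxy)phenyl]methanol | OCc1c(OCOC)cc(O[Si](C(C)C)(C(C)C)C(C)C)cc1OCOC | intermediate
12 | 2,6-bis(methoxymethoxy)-4-(triisopropylsilyloxy)benzyl methanesulfonate | CS(=O)(=O)OCc1c(OCOC)cc(O[Si](C(C)C)(C(C)C)C(C)C)cc1OCOC | intermediate
13 | 2,6-bis(methoxymethoxy)-4-(triisopropylsilyloxy)benzyl chloride | ClCc1c(OCOC)cc(O[Si](C(C)C)(C(C)C)C(C)C)cc1OCOC | intermediate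
14 | trimethylaluminium | C[Al](C)C | starting material
15 | [(1E,5R)-5-(tert-butyldimethylsilyloxy)-2,6-dimethylhepta-1,6-dien-1-yl]dimethylalane | C=C(C)[C@H](O[Si](C)(C)C(C)(C)C)CC/C(C)=C/[Al](C)C | intermediate
16 | 2-[(2E,6R)-6-(tert-butyldimethylsilyloxy)-3,7-dimethylocta-2,7-dien-1-yl]-1,3-bis(methoxymethoxy)-5-(triisopropylsilyloxy)benzene | C=C(C)[C@H](O[Si](C)(C)C(C)(C)C)CC/C(C)=C/Cc1c(OCOC)cc(O[Si](C(C)C)(C(C)C)C(C)C)cc1OCOC | intermediate
17 | 4-[(2E,6R)-6-(tert-butyldimethylsilyloxy)-3,7-dimethylocta-2,7-dien-1-yl]-3,5-bis(methoxymethoxy)phenol | C=C(C)[C@H](O[Si](C)(C)C(C)(C)C)CC/C(C)=C/Cc1c(OCOC)cc(O)cc1OCOC | intermediate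
18 | 3-[(2E,6R)-6-(tert-butyldimethylsilyloxy)-3,7-dimethylocta-2,7-dien-1-yl]-6-hydroxy-2,4-bis(methoxymethoxy)benzaldehyde | C=C(C)[C@H](O[Si](C)(C)C(C)(C)C)CC/C(C)=C/Cc1c(OCOC)cc(O)c(C=O)c1OCOC | intermediate
19 | ethynylmagnesium bromide | C#C[Mg]Br | starting material
20 | 1-{3-[(2E,6R)-6-(tert-butyldimethylsilyloxy)-3,7-dimethylocta-2,7-dien-1-yl]-6-hydroxy-2,4-bis(methoxymethoxy)phenyl}prop-2-yn-1-ol (carbinol epimers) | C=C(C)[C@H](O[Si](C)(C)C(C)(C)C)CC/C(C)=C/Cc1c(OCOC)cc(O)c(C(O)C#C)c1OCOC | intermediate
21 | 1-{3-[(2E,6R)-6-(tert-butyldimethylsilyloxy)-3,7-dimethylocta-2,7-dien-1-yl]-6-hydroxy-2,4-bis(methoxymethoxy)phenyl}prop-2-yn-1-one | C=C(C)[C@H](O[Si](C)(C)C(C)(C)C)CC/C(C)=C/Cc1c(OCOC)cc(O)c(C(=O)C#C)c1OCOC | intermediate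
22 | 6-[(2E,6R)-6-(tert-butyldimethylsilyloxy)-3,7-dimethylocta-2,7-dien-1-yl]-5,7-bis(methoxymethoxy)-4H-chromen-4-one | C=C(C)[C@H](O[Si](C)(C)C(C)(C)C)CC/C(C)=C/Cc1c(OCOC)cc2occc(=O)c2c1OCOC | intermediate
23 | 4-bromobenzene-1,2-diol | Oc1ccc(Br)cc1O | starting material
24 | 4-bromo-1,2-bis(methoxymethoxy)benzene | COCOc1ccc(Br)cc1OCOC | intermediate
25 | [3,4-bis(methoxymethoxy)phenyl]lithium | COCOc1ccc([Li])cc1OCOC | intermediate
26 | [3,4-bis(methoxymethoxy)phenyl]boronic acid | COCOc1ccc(B(O)O)cc1OCOC | intermediate
27 | (2S)-2-[3,4-bis(methoxymethoxy)phenyl]-6-[(2E,6R)-6-(tert-butyldimethylsilyloxy)-3,7-dimethylocta-2,7-dien-1-yl]-5,7-bis(methoxymethoxy)-2,3-dihydro-4H-chromen-4-one | C=C(C)[C@H](O[Si](C)(C)C(C)(C)C)CC/C(C)=C/Cc1c(OCOC)cc2c(c1OCOC)C(=O)C[C@@H](c1ccc(OCOC)c(OCOC)c1)O2 | intermediate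
28 | (2S)-2-(3,4-dihydroxyphenyl)-5,7-dihydroxy-6-[(2E,6R)-6-hydroxy-3,7-dimethylocta-2,7-dien-1-yl]-2,3-dihydro-4H-chromen-4-one | C=C(C)[C@H](O)CC/C(C)=C/Cc1c(O)cc2c(c1O)C(=O)C[C@@H](c1ccc(O)c(O)c1)O2 | target

**Step count and risks**

Total steps: 17. Longest linear sequence: 11 steps (steps 1–4 or 5–8, then 9–13, 16 and 17).

Steps most likely to fail:

1. Step 9. The aluminium Lewis acids may ionise the very electron-rich benzylic chloride and trigger Friedel–Crafts self-alkylation. Residual methylalanes may transfer methyl instead of the alkenyl group. Any loss of regiocontrol in the carbometalation cannot be corrected once the chain is on the ring. The fallback sets out from 7 and 13 and comes back to the route at 16. Alane 15, generated from 7 and 14 as in step 9, would be quenched with iodine at low temperature to give (3R,6E)-3-(tert-butyldimethylsilyloxy)-7-iodo-2,6-dimethylhepta-1,6-diene F1, which can be purified and checked for geometry. Chloride 13 would be converted by zinc dust/LiCl insertion in THF into 2,6-bis(methoxymethoxy)-4-(triisopropylsilyloxy)benzylzinc chloride F2. A Pd-catalysed Negishi coupling of F1 with F2 (Pd(OAc)2/SPhos, THF, rt) would then give 16. The benzylic partner becomes the nucleophile, so neither a free benzylic cation nor methylalanes are present when the C1″–C2″ bond forms.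

2. Step 16. Insertion into the electron-rich 5,7-dioxygenated chromone may be slow, the electron-rich boronic acid may protodeboronate, and reversible retro-oxa-Michael opening of the flavanone or imperfect facial control may erode the configuration at C2. The fallback sets out from 22 and comes back at 27. Aqueous NaOH/EtOH would cleave the pyranone ring with loss of formate to give 1-{3-[(2E,6R)-6-(tert-butyldimethylsilyloxy)-3,7-dimethylocta-2,7-dien-1-yl]-6-hydroxy-2,4-bis(methoxymethoxy)phenyl}ethan-1-one F3. Claisen–Schmidt condensation with 3,4-bis(methoxymethoxy)benzaldehyde (KOH, EtOH, rt) would give the (E)-2′-hydroxychalcone F4. A cinchona-alkaloid thiourea catalyst (the quinine- or quinidine-derived member, whichever favours 2S) would then close the C2–O1 bond by enantioselective intramolecular oxa-Michael addition to give 27. Because C6″ is fixed, the unwanted C2 epimer is a diastereomer and could be removed by chromatography on a chiral phase if enrichment is needed.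

3. Step 17. Protic acid may add the C5 or C7 phenol across the C2″=C3″ alkene (chroman formation), solvolyse or transpose the allylic C6″ alcohol with loss of its configuration, or leave MOM groups partly in place. The fallback sets out from 27 and comes back at 28. ZnBr2/n-PrSH in CH2Cl2 (0 °C → rt, short contact) would remove the four aryl MOM groups by acetal transfer to the thiol while the allylic oxygen stays silylated, giving (2S)-6-[(2E,6R)-6-(tert-butyldimethylsilyloxy)-3,7-dimethylocta-2,7-dien-1-yl]-2-(3,4-dihydroxyphenyl)-5,7-dihydroxy-2,3-dihydro-4H-chromen-4-one F5. Buffered HF·pyridine in THF/pyridine at 0 °C would then remove the TBS group to give 28 without exposure to strong protic acid or base.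

**Further compounds**

F1 | step 9 | (3R,6E)-3-(tert-butyldimethylsilyloxy)-7-iodo-2,6-dimethylhepta-1,6-diene | C=C(C)[C@H](O[Si](C)(C)C(C)(C)C)CC/C(C)=C/I
F2 | step 9 | 2,6-bis(methoxymethoxy)-4-(triisopropylsilyloxy)benzylzinc chloride | Cl[Zn]Cc1c(OCOC)cc(O[Si](C(C)C)(C(C)C)C(C)C)cc1OCOC
F3 | step 16 | 1-{3-[(2E,6R)-6-(tert-butyldimethylsilyloxy)-3,7-dimethylocta-2,7-dien-1-yl]-6-hydroxy-2,4-bis(methoxymethoxy)phenyl}ethan-1-one | C=C(C)[C@H](O[Si](C)(C)C(C)(C)C)CC/C(C)=C/Cc1c(OCOC)cc(O)c(C(C)=O)c1OCOC
F4 | step 16 | (2E)-3-[3,4-bis(methoxymethoxy)phenyl]-1-{3-[(2E,6R)-6-(tert-butyldimethylsilyloxy)-3,7-dimethylocta-2,7-dien-1-yl]-6-hydroxy-2,4-bis(methoxymethoxy)phenyl}prop-2-en-1-one | C=C(C)[C@H](O[Si](C)(C)C(C)(C)C)CC/C(C)=C/Cc1c(OCOC)cc(O)c(C(=O)/C=C/c2ccc(OCOC)c(OCOC)c2)c1OCOC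
F5 | step 17 | (2S)-6-[(2E,6R)-6-(tert-butyldimethylsilyloxy)-3,7-dimethylocta-2,7-dien-1-yl]-2-(3,4-dihydroxyphenyl)-5,7-dihydroxy-2,3-dihydro-4H-chromen-4-one | C=C(C)[C@H](O[Si](C)(C)C(C)(C)C)CC/C(C)=C/Cc1c(O)cc2c(c1O)C(=O)C[C@@H](c1ccc(O)c(O)c1)O2
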